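## Analysis of the target

The target is a flavone in which ring A (C4a to C8a) is fused to the pyranone ring C (O1, C2, C3, C4) and ring B sits on C2, and in flavone terms it is 5,7,2',5'-tetrahydroxy-6,8,4'-trimethoxyflavone. It has no stereocentre and no double-bond geometry to set, so the whole task is to place seven oxygen substituents and to keep three methyl ethers distinct from four free hydroxyls. Ring A has no hydrogen (C5 OH, C6 OMe, C7 OH, C8 OMe, C8a O1, C4a acyl), so no position can be reached by a late electrophilic substitution, and a global demethylation at the end is ruled out. Ring B is a methoxyhydroquinone (C2' and C5' hydroxyls para to each other) that oxidises easily to a quinone once free, and the pyranone opens in hot aqueous base, so the last steps must be mild and close to neutral. Ring A has a hidden symmetry, because if O1 and the C5 oxygen are treated alike it is a 2-acylresorcinol with a mirror plane through C7 and C4a. The plan rests on C8a and C4a, two neighbouring carbons that carry an oxygen (O1) and an acyl carbon (C4), which is the pair of groups a carboxylic acid hands to the two ends of an aryne; with an arylpropiolic acid the transferred acyl group also brings C3, C2 and ring B, so ring C can close in the same flask. The difficulty is the direction of addition across C4a≡C8a, which is decided only by the difference between the substituents at C5 and C8.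

## Retrosynthetic reasoning

Target 19 is traced back to the tribenzyl ether 18. The three hydroxyls at C7, C2' and C5' are masked as benzyl ethers because hydrogenolysis is neutral, leaves methyl ethers alone, and frees the oxidation-prone hydroquinone only in the last flask.

The C5 hydroxyl of 18 is traced back to the aryl triflate 17 by cleavage of the S–O bond. The triflate is not an ordinary protecting group here. It is the twin of the leaving group that made the aryne, and it is the substituent meant to steer the addition.

Flavone 17 is cut at C8a–O1, C4a–C4 and O1–C2, which gives the silyl bis-triflate 9 and the arylpropiolic acid 14. Forward, fluoride turns 9 into aryne 15, the carboxylate of 14 adds with its oxygen at C8a, the C4a anion takes the acyl carbon, and the phenoxide of the resulting ynone 16 closes ring C at C2. The cut is made here because it joins two fragments of similar size in one operation and puts ring B, C2, C3 and C4 in together. Because 9 is symmetric, either triflate can leave and the same aryne forms.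

Bis-triflate 9 comes from the silylresorcinol 8 by double triflation. The C–Si bond of 8 is traced back to the C–Br bond of the bis(silyl ether) 6 by a retro-Brook shift through phenoxide 7, and 6 to the bromoresorcinol 5. Bromide 5 comes from resorcinol 4, whose C2 is the only ring position that still has hydrogen, so the halogenation has no choice of site.

Resorcinol 4 is cut at its two phenolic C–O bonds back to the dibromide 3, and 3 comes from the benzyl ether 2 by double bromination para to the two methoxy groups. Ether 2 is the benzyl ether of 2,6-dimethoxyphenol 1, which already carries the OMe/OH/OMe triad of C6, C7 and C8 and no carbon substituent that would have to be removed later.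

Acid 14 is cut at the aryl–alkyne bond into the aryl iodide 12 and propiolic acid 13. Iodide 12 comes from the dibenzyl ether 11 by iodination para to the methoxy group, and 11 from methoxyhydroquinone 10.

## Alternatives that were turned down

Alternative 1: Ring A is made last, by cutting C8–C8a and C5–C6 on a pyranone that already carries ring B.
- Forward reaction: the doubly deprotonated form of 1,3-dimethoxyacetone A3 would displace the methylsulfanyl group at the future C8a of methyl 6-[2,5-bis(benzyloxy)-4-methoxyphenyl]-2-(methylsulfanyl)-4-oxo-4H-pyran-3-carboxylate A2. It would then acylate at the ester carbon of A2 and enolise to the resorcinol ring of 2-[2,5-bis(benzyloxy)-4-methoxyphenyl]-5,7-dihydroxy-6,8-dimethoxy-4H-chromen-4-one A1.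
- For it: A3 is symmetric, so all four ring A oxygens arrive in their places with no regiochemical question, and A1 has the C5 and C7 hydroxyls already free.
- Against it: A2 is a linear construct with ring B attached early. Its pyranone offers C6 and C4 as well as the methylsulfanyl-bearing carbon to a hard carbanion, and attack at C6 opens the heterocycle. The bis-enolate of A3 is a hindered, weak nucleophile that must react twice at carbons each already bearing a methoxy group.
- Comparison: on positional certainty in ring A the route through A1 is the stronger plan. The chosen strategy offers convergence, two stable fragments, and a known reaction class for every bond it forms.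

Alternative 2: Ring C is cut only at C8a–O1.
- Forward reaction: a copper-catalysed Ullmann-type O-arylation in which the enol oxygen of 1-[4-(benzyloxy)-2,6-dibromo-3,5-dimethoxyphenyl]-3-[2,5-bis(benzyloxy)-4-methoxyphenyl]propane-1,3-dione A4 displaces one of two equivalent bromides. The product is 7-(benzyloxy)-2-[2,5-bis(benzyloxy)-4-methoxyphenyl]-5-bromo-6,8-dimethoxy-4H-chromen-4-one A5.
- For it: the symmetric dibromide A4 removes any positional question, and intramolecular O-arylation of such diketones is dependable.
- Against it: A5 still has bromine where C5 needs oxygen, so a further C–Br to C–O exchange must be run on a position flanked on both sides, on a finished chromone that opens in base. The doubly ortho-substituted aroyl unit of A4 is hindered in its own assembly, and the sequence is linear and longer.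
- Comparison: the ring closure of A4 to A5 is more predictable than an aryne addition, and this is conceded. The chosen strategy instead has the C5 oxygen in place from the start, forms three bonds in its key step instead of one, and needs no late metal-mediated oxygenation.

Alternative 3: Ring C is cut at C4a–C4, C4–C3 and O1–C2 into three components.
- Forward reaction: 5-(benzyloxy)-2-iodo-4,6-dimethoxybenzene-1,3-diol A6, 1,4-bis(benzyloxy)-2-ethynyl-5-methoxybenzene A7 and carbon monoxide A8 combine in a palladium-catalysed carbonylative Sonogashira coupling in a secondary amine. Cyclisation in the same flask gives 7-(benzyloxy)-2-[2,5-bis(benzyloxy)-4-methoxyphenyl]-5-hydroxy-6,8-dimethoxy-4H-chromen-4-one A9. A9 has the same structure as 18, so this plan would rejoin the chosen route one step before the target.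
- For it: the carbon–iodine bond of the symmetric A6 fixes the acyl position, so there is no direction-of-addition risk, and A8 supplies C4 as a one-carbon unit at no cost in steps. It is also shorter: A6 is one step from 4, A9 carries the free C5 hydroxyl directly, and the silylation, silyl migration, triflation and triflate cleavage all fall away.
- Against it: the iodine of A6 sits between two free hydroxyls on a ring with five oxygens, so oxidative addition is slow. Insertion of A8 at the hindered arylpalladium must outrun direct alkynylation by A7, which would end in closure of a five-membered furan ring that lacks C4 instead of in A9. A 5-exo closure of the alkynone also competes, A6 is air-sensitive under the amine, A7 can homocouple, and A8 is a toxic gas that must be held at a steady pressure.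
- Comparison: on step count and on positional certainty this alternative is stronger, since A9 would be reached from 4 in two steps. The chosen strategy offers a metal-free union with no branch between carbonylation by A8 and direct coupling, a storable bis-triflate in place of the oxidation-prone A6, and an acid partner that cannot dimerise as A7 can. It pays for this with the regiochemical risk of the aryne step.

Key step: step 11

Remark: flavone numbering (O1, C2 to C8a, primed numbers for ring B) is used for the chromenones and for the atoms of their precursors that end up there. The target has no stereocentre, so no stereochemical assumption is needed.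

## Route

Step 1
Reactants: 1 2,6-dimethoxyphenol
Product: 2 2-(benzyloxy)-1,3-dimethoxybenzene
Conditions: BnBr, K2CO3, DMF, 60 °C
Reagents that add atoms: benzyl bromide, BrCc1ccccc1
Why: Williamson etherification of the single phenol; the benzyl group marks the oxygen that becomes the C7 hydroxyl and keeps it distinct from the two methyl ethers.

Step 2
Reactants: 2 2-(benzyloxy)-1,3-dimethoxybenzene
Product: 3 3-(benzyloxy)-1,5-dibromo-2,4-dimethoxybenzene
Conditions: NBS (2.1 equiv), MeCN, 0 °C to rt, dark
Reagents that add atoms: N-bromosuccinimide, O=C1CCC(=O)N1Br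
Why: Electrophilic aromatic bromination; each bromine enters para to one methoxy group and ortho to the other, whereas the remaining position is activated only by the central benzyloxy group, which its two neighbours twist out of conjugation, as in the bromination of 1,2,3-trimethoxybenzene.

Step 3
Reactants: 3 3-(benzyloxy)-1,5-dibromo-2,4-dimethoxybenzene
Product: 4 5-(benzyloxy)-4,6-dimethoxybenzene-1,3-diol
Conditions: Pd2(dba)3, tBuXPhos, KOH, 1,4-dioxane/H2O, 100 °C, degassed; then HCl (aq)
Reagents that add atoms: potassium hydroxide, [K+].[OH-]
Why: Palladium-catalysed hydroxylation of aryl bromides (C–O cross-coupling with hydroxide); the bulky biaryl phosphine favours reductive elimination of the phenoxide over diaryl ether formation, and each bromide has only one ortho substituent.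

Step 4
Reactants: 4 5-(benzyloxy)-4,6-dimethoxybenzene-1,3-diol
Product: 5 5-(benzyloxy)-2-bromo-4,6-dimethoxybenzene-1,3-diol
Conditions: NBS (1.0 equiv), CH2Cl2/MeCN, −40 °C, under Ar
Reagents that add atoms: N-bromosuccinimide, O=C1CCC(=O)N1Br
Why: Electrophilic bromination; C2 is the only ring position that still has hydrogen and lies ortho to both hydroxyls, so the site is not in question, and low temperature with exact stoichiometry limits oxidation of the electron-rich ring.

Step 5
Reactants: 5 5-(benzyloxy)-2-bromo-4,6-dimethoxybenzene-1,3-diol
Product: 6 {[5-(benzyloxy)-2-bromo-4,6-dimethoxy-1,3-phenylene]bis(oxy)}bis(trimethylsilane)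
Conditions: HMDS, THF, 65 °C; volatiles removed, used crude
Reagents that add atoms: hexamethyldisilazane, C[Si](C)(C)N[Si](C)(C)C
Why: O-silylation of both phenols with loss of ammonia; it places a silyl group on each oxygen next to the bromide, ready for the migration.

Step 6
Reactants: 6 {[5-(benzyloxy)-2-bromo-4,6-dimethoxy-1,3-phenylene]bis(oxy)}bis(trimethylsilane)
Product: 8 5-(benzyloxy)-4,6-dimethoxy-2-(trimethylsilyl)benzene-1,3-diol, via lithium silyloxy silylphenoxide 7 (not isolated)
Conditions: n-BuLi, THF, −78 °C to rt; then MeOH, 0 °C; NH4Cl (aq)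
Reagents that add atoms: none
Why: Bromine–lithium exchange followed by a retro-Brook rearrangement (1,3 O-to-C silyl shift) driven by formation of the lithium phenoxide; methanol in the basic mixture then cleaves the remaining aryl silyl ether, and the work-up is kept near neutral because the silicon-bearing carbon is open to ipso protonation.

Step 7
Reactants: 8 5-(benzyloxy)-4,6-dimethoxy-2-(trimethylsilyl)benzene-1,3-diol
Product: 9 5-(benzyloxy)-4,6-dimethoxy-2-(trimethylsilyl)-1,3-phenylene bis(trifluoromethanesulfonate)
Conditions: Tf2O, pyridine, CH2Cl2, −20 to 0 °C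
Reagents that add atoms: trifluoromethanesulfonic anhydride, O=S(=O)(OS(=O)(=O)C(F)(F)F)C(F)(F)F
Why: O-sulfonylation of both phenols, the usual way to 2-silylaryl triflates; the product is symmetric, so the later loss of either triflate gives the same aryne.

Step 8
Reactants: 10 methoxyhydroquinone (2-methoxybenzene-1,4-diol)
Product: 11 1,4-bis(benzyloxy)-2-methoxybenzene
Conditions: BnBr, K2CO3, DMF, 60 °C, under N2
Reagents that add atoms: benzyl bromide, BrCc1ccccc1
Why: Double Williamson etherification; nitrogen keeps the hydroquinone from oxidising before both oxygens are capped.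

Step 9
Reactants: 11 1,4-bis(benzyloxy)-2-methoxybenzene
Product: 12 1,4-bis(benzyloxy)-2-iodo-5-methoxybenzene
Conditions: NIS, CF3CO2H (cat.), MeCN, 0 °C to rt
Reagents that add atoms: N-iodosuccinimide, O=C1CCC(=O)N1I
Why: Electrophilic iodination; the position para to the methoxy group and ortho to a benzyloxy group is the most activated one, as in the 5-substitution of 1,2,4-trialkoxybenzenes.

Step 10
Reactants: 12 1,4-bis(benzyloxy)-2-iodo-5-methoxybenzene; 13 propiolic acid
Product: 14 3-[2,5-bis(benzyloxy)-4-methoxyphenyl]prop-2-ynoic acid
Conditions: Pd(PPh3)4, DBU, DMSO, 35 °C; then cold HCl (aq)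
Reagents that add atoms: none
Why: Copper-free Sonogashira coupling of an aryl iodide with propiolic acid as its amidinium carboxylate; the low temperature and the absence of copper keep the arylpropiolic acid from decarboxylating.

Step 11
Reactants: 9 5-(benzyloxy)-4,6-dimethoxy-2-(trimethylsilyl)-1,3-phenylene bis(trifluoromethanesulfonate); 14 3-[2,5-bis(benzyloxy)-4-methoxyphenyl]prop-2-ynoic acid
Product: 17 7-(benzyloxy)-2-[2,5-bis(benzyloxy)-4-methoxyphenyl]-6,8-dimethoxy-4-oxo-4H-chromen-5-yl trifluoromethanesulfonate, via triflyloxy aryne 15 (not isolated), via hydroxyaryl ynone 16 (not isolated)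
Conditions: CsF (4 equiv, dried), 9 (1.3 equiv), THF, 125 °C, sealed tube
Reagents that add atoms: none
Why: Fluoride attacks silicon in 9 and either of the two equivalent triflates leaves, so one aryne 15 forms and keeps a triflyloxy group at C5, while the same base turns 14 into its caesium carboxylate. The carboxylate oxygen adds to C8a, the aryl anion at C4a attacks the ester carbonyl three atoms away through a four-membered intermediate, and its opening gives the phenoxide of ynone 16, an anionic Fries-type O-to-C acyl shift. The closest known reaction type is the formal insertion of arynes into the C–O bond of carboxylic acids, which gives o-hydroxyaryl ketones and, with arylpropiolic acids, flavones. Ring C, the only ring formed, closes by 6-endo-dig conjugate addition of the C8a phenoxide to C2 of the ynone, and the proton of the acid ends up on C3. No stereocentre is formed. The step needs oxygen at C8a and carbon at C4a: the triflyloxy group at C5 is a stronger σ-acceptor and a larger group than the methoxy group at C8, so it should direct the nucleophile to C8a and leave the charge next to itself. It also needs the C4a anion to capture the acyl carbon before it is protonated or loses the second triflate, and for this the route relies on the intramolecular reach of the activated alkynoyl ester and on the dry aprotic medium. The preference for 6-endo over 5-exo closure follows from the polarisation of the ynone, whose β-carbon C2 is the electrophilic site under basic aprotic conditions.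

Step 12
Reactants: 17 7-(benzyloxy)-2-[2,5-bis(benzyloxy)-4-methoxyphenyl]-6,8-dimethoxy-4-oxo-4H-chromen-5-yl trifluoromethanesulfonate
Product: 18 7-(benzyloxy)-2-[2,5-bis(benzyloxy)-4-methoxyphenyl]-5-hydroxy-6,8-dimethoxy-4H-chromen-4-one
Conditions: Et4NOH (aq), 1,4-dioxane, rt; then HCl (aq)
Reagents that add atoms: none
Why: Hydroxide attacks the sulfonyl sulfur of the aryl triflate (S–O cleavage), which the peri carbonyl activates; a competing ipso substitution at C5 would give the same phenol, and the 2-arylpyranone should tolerate aqueous base at room temperature.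

Step 13
Reactants: 18 7-(benzyloxy)-2-[2,5-bis(benzyloxy)-4-methoxyphenyl]-5-hydroxy-6,8-dimethoxy-4H-chromen-4-one
Product: 19 2-(2,5-dihydroxy-4-methoxyphenyl)-5,7-dihydroxy-6,8-dimethoxy-4H-chromen-4-one
Conditions: H2 (1 atm), 10% Pd/C, EtOAc/MeOH, rt; work-up under Ar
Reagents that add atoms: none
Why: Hydrogenolysis of three benzyl aryl ethers; the methyl ethers, the chelated C5 hydroxyl and the C2–C3 double bond of the vinylogous ester should be untouched at 1 atm and room temperature.

## Compound list

1 | 2,6-dimethoxyphenol | COc1cccc(OC)c1O | starting material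
2 | 2-(benzyloxy)-1,3-dimethoxybenzene | COc1cccc(OC)c1OCc1ccccc1 | intermediate
3 | 3-(benzyloxy)-1,5-dibromo-2,4-dimethoxybenzene | COc1c(Br)cc(Br)c(OC)c1OCc1ccccc1 | intermediate
4 | 5-(benzyloxy)-4,6-dimethoxybenzene-1,3-diol | COc1c(O)cc(O)c(OC)c1OCc1ccccc1 | intermediate
5 | 5-(benzyloxy)-2-bromo-4,6-dimethoxybenzene-1,3-diol | COc1c(O)c(Br)c(O)c(OC)c1OCc1ccccc1 | intermediate
6 | {[5-(benzyloxy)-2-bromo-4,6-dimethoxy-1,3-phenylene]bis(oxy)}bis(trimethylsilane) | COc1c(O[Si](C)(C)C)c(Br)c(O[Si](C)(C)C)c(OC)c1OCc1ccccc1 | intermediate
7 | lithium 3-(benzyloxy)-2,4-dimethoxy-6-(trimethylsilyl)-5-[(trimethylsilyl)oxy]phenolate | [Li+].[O-]c1c(OC)c(OCc2ccccc2)c(OC)c(O[Si](C)(C)C)c1[Si](C)(C)C | intermediate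
8 | 5-(benzyloxy)-4,6-dimethoxy-2-(trimethylsilyl)benzene-1,3-diol | COc1c(O)c([Si](C)(C)C)c(O)c(OC)c1OCc1ccccc1 | intermediate
9 | 5-(benzyloxy)-4,6-dimethoxy-2-(trimethylsilyl)-1,3-phenylene bis(trifluoromethanesulfonate) | COc1c(OS(=O)(=O)C(F)(F)F)c([Si](C)(C)C)c(OS(=O)(=O)C(F)(F)F)c(OC)c1OCc1ccccc1 | intermediate
10 | methoxyhydroquinone (2-methoxybenzene-1,4-diol) | COc1cc(O)ccc1O | starting material
11 | 1,4-bis(benzyloxy)-2-methoxybenzene | COc1cc(OCc2ccccc2)ccc1OCc1ccccc1 | intermediate
12 | 1,4-bis(benzyloxy)-2-iodo-5-methoxybenzene | COc1cc(OCc2ccccc2)c(I)cc1OCc1ccccc1 | intermediate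
13 | propiolic acid | C#CC(=O)O | starting material
14 | 3-[2,5-bis(benzyloxy)-4-methoxyphenyl]prop-2-ynoic acid | OC(=O)C#Cc1cc(OCc2ccccc2)c(OC)cc1OCc1ccccc1 | intermediate
15 | 3-(benzyloxy)-2,4-dimethoxy-5,6-didehydrophenyl trifluoromethanesulfonate (aryne C4a≡C8a) | COC1=C(OCc2ccccc2)C(OC)=C(OS(=O)(=O)C(F)(F)F)C#C1 | intermediate
16 | 3-(benzyloxy)-6-{3-[2,5-bis(benzyloxy)-4-methoxyphenyl]prop-2-ynoyl}-5-hydroxy-2,4-dimethoxyphenyl trifluoromethanesulfonate | COc1cc(OCc2ccccc2)c(C#CC(=O)c2c(O)c(OC)c(OCc3ccccc3)c(OC)c2OS(=O)(=O)C(F)(F)F)cc1OCc1ccccc1 | intermediate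
17 | 7-(benzyloxy)-2-[2,5-bis(benzyloxy)-4-methoxyphenyl]-6,8-dimethoxy-4-oxo-4H-chromen-5-yl trifluoromethanesulfonate | COc1cc(OCc2ccccc2)c(-c2cc(=O)c3c(OS(=O)(=O)C(F)(F)F)c(OC)c(OCc4ccccc4)c(OC)c3o2)cc1OCc1ccccc1 | intermediate
18 | 7-(benzyloxy)-2-[2,5-bis(benzyloxy)-4-methoxyphenyl]-5-hydroxy-6,8-dimethoxy-4H-chromen-4-one | COc1cc(OCc2ccccc2)c(-c2cc(=O)c3c(O)c(OC)c(OCc4ccccc4)c(OC)c3o2)cc1OCc1ccccc1 | intermediate
19 | 2-(2,5-dihydroxy-4-methoxyphenyl)-5,7-dihydroxy-6,8-dimethoxy-4H-chromen-4-one | COc1cc(O)c(-c2cc(=O)c3c(O)c(OC)c(O)c(OC)c3o2)cc1O | target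

## Step count and risk

Total step count: 13. Longest linear sequence: 10 steps (steps 1 to 7, then 11, 12 and 13); the ring B branch is steps 8 to 10.

Step 11 (key step).
- Wrong direction of addition: both groups flanking the aryne are σ-acceptors, so the bias is only the difference between triflyloxy and methoxy. Addition of the carboxylate oxygen at C4a instead of C8a would exchange the places of the triflyloxy and methoxy groups relative to the carbonyl.
- Loss of the C4a anion: this anion sits ortho to the remaining triflate. It may expel that triflate and form a second aryne, or be protonated before it captures the acyl carbon.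
- Decarboxylation: the caesium propiolate may lose CO2 at 125 °C.
- Fallback: it sets out from 5 and 14 and comes back at 18, fixing the acyl position by a carbon–halogen bond instead of by aryne polarisation. Bromoresorcinol 5 is capped with MOMCl and NaH in DMF to give 1-(benzyloxy)-4-bromo-2,6-dimethoxy-3,5-bis(methoxymethoxy)benzene F1. Acid 14 is coupled with MeNHOMe·HCl and EDC·HCl in CH2Cl2 to give 3-[2,5-bis(benzyloxy)-4-methoxyphenyl]-N-methoxy-N-methylprop-2-ynamide F2. Bromine–lithium exchange on F1 (n-BuLi, THF, −78 °C) and addition of the aryllithium to F2 should give 1-[4-(benzyloxy)-3,5-dimethoxy-2,6-bis(methoxymethoxy)phenyl]-3-[2,5-bis(benzyloxy)-4-methoxyphenyl]prop-2-yn-1-one F3. HCl in MeOH removes both acetals to give 1-[4-(benzyloxy)-2,6-dihydroxy-3,5-dimethoxyphenyl]-3-[2,5-bis(benzyloxy)-4-methoxyphenyl]prop-2-yn-1-one F4. K2CO3 in acetone then closes ring C 6-endo through either of the two equivalent hydroxyls to give 18.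

Step 3.
- What may go wrong: the second C–O coupling may stall on the bromophenoxide, hydrodebromination may compete, and the dianion of the product may be oxidised by air in hot base.
- Fallback: from 3 back to 4 by making C–B bonds first. Miyaura borylation (B2pin2, Pd(dppf)Cl2, KOAc, 1,4-dioxane, 90 °C) should give 2,2'-[5-(benzyloxy)-4,6-dimethoxy-1,3-phenylene]bis(4,4,5,5-tetramethyl-1,3,2-dioxaborolane) F5. Oxidation with NaBO3·4H2O in THF/H2O at room temperature then gives 4 without strong base or heat.

Step 4.
- What may go wrong: the positive-bromine reagent may oxidise the pentaoxygenated resorcinol instead of brominating it, or halogenate a second time at the ipso carbon with loss of aromaticity.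
- Fallback: from 4 to 8 by directed metalation, which places silicon directly and bypasses 5, 6 and 7. Resorcinol 4 is acylated with ClCONEt2 and K2CO3 in MeCN to give 5-(benzyloxy)-4,6-dimethoxy-1,3-phenylene bis(N,N-diethylcarbamate) F6. Lithiation between the two carbamates (s-BuLi, TMEDA, THF, −78 °C) with TMSCl quench gives 5-(benzyloxy)-4,6-dimethoxy-2-(trimethylsilyl)-1,3-phenylene bis(N,N-diethylcarbamate) F7. Reductive removal of both carbamates with LiAlH4 in THF gives 8.

Step 10.
- What may go wrong: the product acid may decarboxylate under palladium and amine, and the terminal alkyne so formed may couple a second time with the iodide. Oxidative addition into the electron-rich, ortho-alkoxy iodide may also be slow.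
- Fallback: from 11 to 14 by one-carbon homologation of an aldehyde, with no cross-coupling. Vilsmeier–Haack formylation of 11 (POCl3, DMF) should give 2,5-bis(benzyloxy)-4-methoxybenzaldehyde F8, at the same position as the iodination. Corey–Fuchs olefination (CBr4, PPh3, CH2Cl2) gives 1,4-bis(benzyloxy)-2-(2,2-dibromoethenyl)-5-methoxybenzene F9. n-BuLi (2.1 equiv, THF, −78 °C) followed by CO2 gives 14.

Step 13.
- What may go wrong: the C2–C3 double bond may be saturated before the hindered C7 benzyl ether, flanked by two methoxy groups, is cleaved. The freed ring B hydroquinone may be oxidised by air during work-up.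
- Fallback: from 18 to 19 by Lewis-acid debenzylation without hydrogen, using BCl3 and pentamethylbenzene as cation scavenger in CH2Cl2 at −78 °C with a methanol quench. No new compound is made on the way.

## Further compounds

F1 | step 11 | 1-(benzyloxy)-4-bromo-2,6-dimethoxy-3,5-bis(methoxymethoxy)benzene | COCOc1c(Br)c(OCOC)c(OC)c(OCc2ccccc2)c1OC
F2 | step 11 | 3-[2,5-bis(benzyloxy)-4-methoxyphenyl]-N-methoxy-N-methylprop-2-ynamide | CON(C)C(=O)C#Cc1cc(OCc2ccccc2)c(OC)cc1OCc1ccccc1
F3 | step 11 | 1-[4-(benzyloxy)-3,5-dimethoxy-2,6-bis(methoxymethoxy)phenyl]-3-[2,5-bis(benzyloxy)-4-methoxyphenyl]prop-2-yn-1-one | COCOc1c(C(=O)C#Cc2cc(OCc3ccccc3)c(OC)cc2OCc2ccccc2)c(OCOC)c(OC)c(OCc2ccccc2)c1OC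
F4 | step 11 | 1-[4-(benzyloxy)-2,6-dihydroxy-3,5-dimethoxyphenyl]-3-[2,5-bis(benzyloxy)-4-methoxyphenyl]prop-2-yn-1-one | COc1cc(OCc2ccccc2)c(C#CC(=O)c2c(O)c(OC)c(OCc3ccccc3)c(OC)c2O)cc1OCc1ccccc1
F5 | step 3 | 2,2'-[5-(benzyloxy)-4,6-dimethoxy-1,3-phenylene]bis(4,4,5,5-tetramethyl-1,3,2-dioxaborolane) | COc1c(B2OC(C)(C)C(C)(C)O2)cc(B2OC(C)(C)C(C)(C)O2)c(OC)c1OCc1ccccc1
F6 | step 4 | 5-(benzyloxy)-4,6-dimethoxy-1,3-phenylene bis(N,N-diethylcarbamate) | CCN(CC)C(=O)Oc1cc(OC(=O)N(CC)CC)c(OC)c(OCc2ccccc2)c1OC
F7 | step 4 | 5-(benzyloxy)-4,6-dimethoxy-2-(trimethylsilyl)-1,3-phenylene bis(N,N-diethylcarbamate) | CCN(CC)C(=O)Oc1c([Si](C)(C)C)c(OC(=O)N(CC)CC)c(OC)c(OCc2ccccc2)c1OC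
F8 | step 10 | 2,5-bis(benzyloxy)-4-methoxybenzaldehyde | COc1cc(OCc2ccccc2)c(C=O)cc1OCc1ccccc1
F9 | step 10 | 1,4-bis(benzyloxy)-2-(2,2-dibromoethenyl)-5-methoxybenzene | COc1cc(OCc2ccccc2)c(C=C(Br)Br)cc1OCc1ccccc1
F0 | step 13 | none | none
A1 | alternative 1 | 2-[2,5-bis(benzyloxy)-4-methoxyphenyl]-5,7-dihydroxy-6,8-dimethoxy-4H-chromen-4-one | COc1cc(OCc2ccccc2)c(-c2cc(=O)c3c(O)c(OC)c(O)c(OC)c3o2)cc1OCc1ccccc1
A2 | alternative 1 | methyl 6-[2,5-bis(benzyloxy)-4-methoxyphenyl]-2-(methylsulfanyl)-4-oxo-4H-pyran-3-carboxylate | COC(=O)c1c(SC)oc(-c2cc(OCc3ccccc3)c(OC)cc2OCc2ccccc2)cc1=O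
A3 | alternative 1 | 1,3-dimethoxyacetone | COCC(=O)COC
A4 | alternative 2 | 1-[4-(benzyloxy)-2,6-dibromo-3,5-dimethoxyphenyl]-3-[2,5-bis(benzyloxy)-4-methoxyphenyl]propane-1,3-dione | COc1cc(OCc2ccccc2)c(C(=O)CC(=O)c2c(Br)c(OC)c(OCc3ccccc3)c(OC)c2Br)cc1OCc1ccccc1
A5 | alternative 2 | 7-(benzyloxy)-2-[2,5-bis(benzyloxy)-4-methoxyphenyl]-5-bromo-6,8-dimethoxy-4H-chromen-4-one | COc1cc(OCc2ccccc2)c(-c2cc(=O)c3c(Br)c(OC)c(OCc4ccccc4)c(OC)c3o2)cc1OCc1ccccc1
A6 | alternative 3 | 5-(benzyloxy)-2-iodo-4,6-dimethoxybenzene-1,3-diol | COc1c(O)c(I)c(O)c(OC)c1OCc1ccccc1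
A7 | alternative 3 | 1,4-bis(benzyloxy)-2-ethynyl-5-methoxybenzene | COc1cc(OCc2ccccc2)c(C#C)cc1OCc1ccccc1
A8 | alternative 3 | carbon monoxide | [C-]#[O+]
A9 | alternative 3 | 7-(benzyloxy)-2-[2,5-bis(benzyloxy)-4-methoxyphenyl]-5-hydroxy-6,8-dimethoxy-4H-chromen-4-one | COc1cc(OCc2ccccc2)c(-c2cc(=O)c3c(O)c(OC)c(OCc4ccccc4)c(OC)c3o2)cc1OCc1ccccc1
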